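Start at the solid.

| flask | G | remark | time |
|---|---|---|---|
| south-east | 0.25 M | the very flask that is asked about, followed so far |  |
| flask | 0.25 M |  | 10 h |

south-east run (percent of the G charged)

| time / min | Q / % | E / % | G / % |
|---|---|---|---|
| 6.00 | 0 | 0 | 100.0 |
| 10.0 | 0.5 | 1.5 | 98.5 |
| 20.0 | 0.3 | 3.1 | 95.8 |
| 40.0 | 0.2 | 7.0 | 89.2 |
| 80.0 | 0 | 13.6 | 85.7 |

(readings scatter by 1 percentage point)

- given per volume of solution although it is solid: G
- what was read earlier has a scatter of 1 percentage point, one standard deviation
- steps under discussion: E + X -> J; E <-> Q + X; G <-> E
- at the start none of G is in solution
- what has only dissolved of G counts as not reacted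
- the reaction counts as stopped when no species that holds the G changes by six tenths of a point or more over the second half of the time
- E means what is dissolved; the solid is not counted in it

- which holds at 10 h: what has brought the reaction to rest, or that it has not come to rest (for what has run out or reacted, a solid counts together with what of it has only dissolved) (it is still moving / forward and back rates have come level / all of G has reacted)
- how much Q there is at 10 h, in percent of the G charged
- how much E there is at 10 h, in percent of the G charged

The south-east run is this same flask, so its readings were what I had. E stood at 13.6 % at 80.0 min, when G had lost 14.3 %, so E carried what had left the solid. On E's straight line the whole charge took 9.80 h, about the asked time, so I expected the flask still moving.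

But Q read zero only within a scatter of 1 percentage point, and that bound little. If Q forms at a rate proportional to [E], and [E] climbs in a straight line, Q grows with the square of time. From 80.0 min to 10 h that multiplies Q by 56.2, the square of the ratio of times: the square factor. So on this reckoning a Q hidden at one scatter point at the last reading stood at 56.2 % at the asked time. I took that as my upper mark for Q, not as a value.

The forecast said it is still moving, with Q 3 % (range 0 % to 15 %) and E 70 %, on the ground that “Q stays at zero within the 1-point scatter, so the onward chemistry is very slow”. Its top for Q lay lower than my mark.

The result for this flask was: it is still moving, with Q 28.6 % and E 28.0 %.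

    E + X → J (k = 5.40 × 10⁻⁴ /M/s)
    E ⇌ Q + X (K = 0.450 M, k = 3.58 × 10⁻⁵ /s)
    G ⇌ E, rate k3*(cs3 - [E]) while solid is left; crystals form when [E] > cs3 (solubility = 0.120 M, k = 7.58 × 10⁻⁵ /s)

Against the factor 56.2, Q in this flask reached about half of my mark. The same flask read at 4.0 h has the factor 9.00, so on this reckoning one scatter point at the last reading comes to 9.00 % there. At that reading E stood at 25.3 % and G at 65.3 %, and Q stood at 8.30 %.

(All runs are simulated with constants of no real substance.)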